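The dihydropyran ring of the chroman (O1, C2, C3, C4, C4a, C8a) is disconnected at C4–C3 and O1–C2 into an o-quinone methide (C4=C4a–C8a=O1), released by fluoride from a silyloxybenzyl bromide, and a Z-trisubstituted alkenyl boronate. One oxa-[4+2] cycloaddition closes this ring and sets both stereocentres: the Z-alkene fixes the cis relation between the C3 heteroatom and the C2 side arm, the tertiary C2 terminus and the boron on C3 fix the regiochemistry, and a pinene-derived iminodiacetate cage on boron fixes the absolute sense. The C3–B bond is then oxidised with retention to C3–O; acetylation and a cross-metathesis that completes the 4-hydroxy-4-methylpent-2-enyl arm end the route.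

Key step: step 7

Assumption (chemistry): one enantiomer of ligand 4, chosen by trial, is taken to expose the alkene face that leads to the (2R,3R) cycloadduct; the ligand is made from isopinocampheylamine 1, both enantiomers of which are commercial.

Step 1
Reactants: 1 isopinocampheylamine of the handedness required for (2R,3R)-15; 2 benzyl bromoacetate (2.2 equiv)
Product: 3 dibenzyl N-isopinocampheyliminodiacetate
Conditions: K2CO3, NaI (cat.), MeCN, 60 °C
Reagents that add atoms: none
Why: Double SN2 N-alkylation of the primary amine by the α-bromo ester should stop at the tertiary amine and leaves the pinane stereocentres untouched.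

Step 2
Reactants: 3 dibenzyl N-isopinocampheyliminodiacetate
Product: 4 N-isopinocampheyliminodiacetic acid (chiral ligand for boron)
Conditions: H2 (1 atm), Pd/C (palladium on carbon), MeOH, rt
Reagents that add atoms: none
Why: Hydrogenolysis of the two benzyl esters should free the amino diacid under neutral conditions without touching the N-alkyl group.

Step 3
Reactants: 5 propyne; 6 boron tribromide; 4 ligand diacid
Product: 8 2-[(1Z)-2-bromoprop-1-enyl]-6-isopinocampheyl-1,3,6,2-dioxazaborocane-4,8-dione, via (Z)-(2-bromoprop-1-enyl)dibromoborane 7 (not isolated)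
Conditions: BBr3, CH2Cl2, −78 °C to rt; then 4, 2,6-lutidine, MeCN, 0 °C to rt
Reagents that add atoms: none
Why: Syn-bromoboration (haloboration) of the terminal alkyne puts boron on the terminal carbon with bromine cis to it, and trapping of the dibromoborane by the diacid as the N→B cage fixes this Z-geometry in an air-stable boronate.

Step 4
Reactants: 8 bromoalkenyl cage boronate; 9 allyltributylstannane
Product: 10 2-[(1Z)-2-methylpenta-1,4-dienyl]-6-isopinocampheyl-1,3,6,2-dioxazaborocane-4,8-dione
Conditions: Pd2(dba)3 (cat.), P(2-furyl)3, DMF, 50 °C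
Reagents that add atoms: none
Why: Stille coupling at the C–Br bond should proceed with retention of alkene geometry while the tetracoordinate boron stays inert under anhydrous conditions, leaving boron cis to the new allyl arm.

Step 5
Reactants: 11 methyl 4-hydroxy-3-methylbenzoate
Product: 12 methyl 4-[(tert-butyldimethylsilyl)oxy]-3-methylbenzoate
Conditions: TBSCl, imidazole, DMF, rt
Reagents that add atoms: tert-butyldimethylsilyl chloride, CC(C)(C)[Si](C)(C)Cl
Why: Standard O-silylation of the phenol installs the fluoride-labile trigger for the later quinone methide release.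

Step 6
Reactants: 12 silyl ether
Product: 13 methyl 3-(bromomethyl)-4-[(tert-butyldimethylsilyl)oxy]benzoate
Conditions: NBS, AIBN (cat.), PhCF3, reflux
Reagents that add atoms: N-bromosuccinimide, O=C1CCC(=O)N1Br
Why: Wohl–Ziegler radical bromination should take place at the only benzylic position, the ester deactivating the ring towards electrophilic bromination.

Step 7
Reactants: 13 silyloxybenzyl bromide (2.5 equiv, added over 6 h); 10 Z-dienyl cage boronate
Product: 15 methyl (2R,3R)-2-methyl-2-(prop-2-enyl)-3-[6-isopinocampheyl-4,8-dioxo-1,3,6,2-dioxazaborocan-2-yl]-3,4-dihydro-2H-chromene-6-carboxylate, via o-quinone methide 14 (not isolated)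
Conditions: CsF, MeCN, 60 °C, slow addition of 13
Reagents that add atoms: none
Why: Proposed new method: fluoride removes the silyl group of 13 and the phenoxide expels bromide to give o-quinone methide 14, whose O1=C8a–C4a=C4 heterodiene adds across the Z-alkene of 10 in an inverse-electron-demand oxa-Diels–Alder reaction; the closest known type is the cycloaddition of o-quinone methides with unactivated trisubstituted alkenes, and an alkenyl boronate has not been shown as the 2π partner. The dihydropyran ring is closed by the concerted, asynchronous suprafacial [4+2] addition itself, the C4–C3 bond leading and the O1–C2 bond following. Regiochemistry needs the methylene on the boron-bearing CH and the oxygen on the disubstituted carbon, and this is secured because the positive charge that builds at C2 is tertiary and is stabilised by the electron-rich tetracoordinate C–B bond, while the saturated boron cannot hand its alkenyl group to the methylene as trigonal boronates do. The cis relation of boron at C3 and the allyl arm at C2 follows from the Z-geometry, and the unsubstituted methylene terminus leaves no endo/exo question. The absolute configuration at C2 and C3 is controlled by the isopinocampheyl group on nitrogen, which screens one alkene face as it does in peracid epoxidation of alkenyl boronates of this ligand, and any minor diastereomer should be removable by chromatography on silica. Site selectivity for the trisubstituted alkene over the vinyl group rests on its higher substitution, and slow addition of 13 keeps 14 from oligomerising.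

Step 8
Reactants: 15 chromanyl cage boronate
Product: 16 methyl (2R,3R)-3-hydroxy-2-methyl-2-(prop-2-enyl)-3,4-dihydro-2H-chromene-6-carboxylate
Conditions: NaOH (1 M aq), 30% H2O2, THF, 0 °C to rt
Reagents that add atoms: hydrogen peroxide, OO
Why: Hydroxide opens the iminodiacetate cage and hydroperoxide then oxidises the C3–B bond by 1,2-migration from boron to oxygen with retention (organoborane oxidation), so the 3R configuration is kept.

Step 9
Reactants: 16 chromanol
Product: 17 methyl (2R,3R)-3-acetoxy-2-methyl-2-(prop-2-enyl)-3,4-dihydro-2H-chromene-6-carboxylate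
Conditions: Ac2O, pyridine, DMAP (cat.), CH2Cl2, rt
Reagents that add atoms: acetic anhydride, CC(=O)OC(C)=O
Why: DMAP-catalysed acylation of the only hydroxyl group should give the acetate without affecting either stereocentre.

Step 10
Reactants: 17 allyl chroman acetate; 18 2-methylbut-3-en-2-ol (5 equiv)
Product: 19 methyl (2R,3R)-3-acetoxy-2-[(2E)-4-hydroxy-4-methylpent-2-enyl]-2-methyl-3,4-dihydro-2H-chromene-6-carboxylate (target)
Conditions: second-generation Hoveyda–Grubbs catalyst RuCl2(H2IMes)(=CH-C6H4-2-OiPr) (5 mol%), CH2Cl2, 40 °C
Reagents that add atoms: none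
Why: Olefin cross-metathesis of the terminal alkene with the hindered tertiary allylic alcohol, which homodimerises slowly, should give the E-disubstituted alkene under thermodynamic control.

Compound list
1 | isopinocampheylamine (the structures do not show its hand) | CC1C(N)CC2CC1C2(C)C | starting material
2 | benzyl bromoacetate | BrCC(=O)OCc1ccccc1 | starting material
3 | dibenzyl N-isopinocampheyliminodiacetate | CC1C(N(CC(=O)OCc3ccccc3)CC(=O)OCc3ccccc3)CC2CC1C2(C)C | intermediate
4 | N-isopinocampheyliminodiacetic acid | CC1C(N(CC(=O)O)CC(=O)O)CC2CC1C2(C)C | intermediate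
5 | propyne | CC#C | starting material
6 | boron tribromide | BrB(Br)Br | starting material
7 | (Z)-(2-bromoprop-1-enyl)dibromoborane | C/C(Br)=C/B(Br)Br | intermediate (not isolated)
8 | 2-[(1Z)-2-bromoprop-1-enyl]-6-isopinocampheyl-1,3,6,2-dioxazaborocane-4,8-dione | CC1C([N+]34CC(=O)O[B-]3(/C=C(/C)Br)OC(=O)C4)CC2CC1C2(C)C | intermediate
9 | allyltributylstannane | C=CC[Sn](CCCC)(CCCC)CCCC | starting material
10 | 2-[(1Z)-2-methylpenta-1,4-dienyl]-6-isopinocampheyl-1,3,6,2-dioxazaborocane-4,8-dione | CC1C([N+]34CC(=O)O[B-]3(/C=C(/C)CC=C)OC(=O)C4)CC2CC1C2(C)C | intermediate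
11 | methyl 4-hydroxy-3-methylbenzoate | COC(=O)c1ccc(O)c(C)c1 | starting material
12 | methyl 4-[(tert-butyldimethylsilyl)oxy]-3-methylbenzoate | COC(=O)c1ccc(O[Si](C)(C)C(C)(C)C)c(C)c1 | intermediate
13 | methyl 3-(bromomethyl)-4-[(tert-butyldimethylsilyl)oxy]benzoate | COC(=O)c1ccc(O[Si](C)(C)C(C)(C)C)c(CBr)c1 | intermediate
14 | methyl 3-methylidene-4-oxocyclohexa-1,5-diene-1-carboxylate (o-quinone methide) | COC(=O)C1=CC(=C)C(=O)C=C1 | intermediate (not isolated)
15 | methyl (2R,3R)-2-methyl-2-(prop-2-enyl)-3-[6-isopinocampheyl-4,8-dioxo-1,3,6,2-dioxazaborocan-2-yl]-3,4-dihydro-2H-chromene-6-carboxylate | CC1C([N+]34CC(=O)O[B-]3([C@@H]5Cc6cc(C(=O)OC)ccc6O[C@]5(C)CC=C)OC(=O)C4)CC2CC1C2(C)C | intermediate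
16 | methyl (2R,3R)-3-hydroxy-2-methyl-2-(prop-2-enyl)-3,4-dihydro-2H-chromene-6-carboxylate | COC(=O)c1ccc2c(c1)C[C@@H](O)[C@@](C)(CC=C)O2 | intermediate
17 | methyl (2R,3R)-3-acetoxy-2-methyl-2-(prop-2-enyl)-3,4-dihydro-2H-chromene-6-carboxylate | COC(=O)c1ccc2c(c1)C[C@@H](OC(C)=O)[C@@](C)(CC=C)O2 | intermediate
18 | 2-methylbut-3-en-2-ol | C=CC(C)(C)O | starting material
19 | methyl (2R,3R)-3-acetoxy-2-[(2E)-4-hydroxy-4-methylpent-2-enyl]-2-methyl-3,4-dihydro-2H-chromene-6-carboxylate | COC(=O)c1ccc2c(c1)C[C@@H](OC(C)=O)[C@@](C)(C/C=C/C(C)(C)O)O2 | target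

Total step count: 10. Longest linear sequence: 8 steps (steps 1, 2, 3, 4, 7, 8, 9, 10).

Steps most likely to fail

Step 7 (proposed new method). The quinone methide may oligomerise faster than it adds to the hindered boron-bearing alkene, facial discrimination by the cage may be weak at 60 °C, and addition to the vinyl group may compete. The fallback uses known chemistry and forms the two bonds in separate steps. It sets out from 10 and 13: a Suzuki–Miyaura coupling (Pd(OAc)2, SPhos, K3PO4, dioxane/H2O, 60 °C, the cage being hydrolysed slowly in situ) should join the benzylic carbon to the boron-bearing alkene carbon with retention of geometry and give methyl 4-[(tert-butyldimethylsilyl)oxy]-3-[(2Z)-3-methylhexa-2,5-dienyl]benzoate F1. Shi epoxidation of the trisubstituted alkene (D-fructose-derived ketone, KHSO5, K2CO3, MeCN/dimethoxymethane/H2O, 0 °C; the ketone enantiomer is chosen for this sense) should give methyl 4-[(tert-butyldimethylsilyl)oxy]-3-{[(2R,3S)-3-methyl-3-(prop-2-enyl)oxiran-2-yl]methyl}benzoate F2. Buffered desilylation (Bu4NF, AcOH, THF, 0 °C) should give the phenol methyl 4-hydroxy-3-{[(2R,3S)-3-methyl-3-(prop-2-enyl)oxiran-2-yl]methyl}benzoate F3, and camphorsulfonic acid in CH2Cl2 should close the pyran by 6-endo attack of the phenol on the tertiary epoxide carbon with inversion. This comes back to the route at 16.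

Step 3. The dibromoborane may isomerise from Z to E before it is trapped, and cage formation with the hindered ligand may be incomplete. The fallback sets out from 5 and replaces steps 3 and 4 by a borylative allylation: copper-catalysed syn-carboboration of propyne (CuCl, Xantphos, NaOtBu, B2pin2, allyl bromide, THF, rt) should give 4,4,5,5-tetramethyl-2-[(1Z)-2-methylpenta-1,4-dienyl]-1,3,2-dioxaborolane F4 with boron and the allyl group cis. Cleavage of the pinacol ester (NaIO4, NH4OAc, acetone/H2O) should give [(1Z)-2-methylpenta-1,4-dienyl]boronic acid F5, and condensation with 4 (toluene/DMSO, Dean–Stark, 110 °C) comes back to the route at 10.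

Step 8. Hydrolysis of the hindered cage may be slow, the methyl ester may be saponified in competition, and the aryloxide may be lost by β-elimination from the intermediate boronate. The fallback sets out from 15 and accepts the saponification: prolonged treatment with excess NaOH and H2O2 (THF/MeOH/H2O, rt) should cleave cage, C–B bond and ester together to give (2R,3R)-3-hydroxy-2-methyl-2-(prop-2-enyl)-3,4-dihydro-2H-chromene-6-carboxylic acid F6, and selective O-methylation of the acid (Me3SiCHN2, toluene/MeOH, 0 °C) comes back to the route at 16.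

Further compounds
F1 | step 7 | methyl 4-[(tert-butyldimethylsilyl)oxy]-3-[(2Z)-3-methylhexa-2,5-dienyl]benzoate | COC(=O)c1ccc(O[Si](C)(C)C(C)(C)C)c(C/C=C(/C)CC=C)c1
F2 | step 7 | methyl 4-[(tert-butyldimethylsilyl)oxy]-3-{[(2R,3S)-3-methyl-3-(prop-2-enyl)oxiran-2-yl]methyl}benzoate | COC(=O)c1ccc(O[Si](C)(C)C(C)(C)C)c(C[C@H]2O[C@@]2(C)CC=C)c1
F3 | step 7 | methyl 4-hydroxy-3-{[(2R,3S)-3-methyl-3-(prop-2-enyl)oxiran-2-yl]methyl}benzoate | COC(=O)c1ccc(O)c(C[C@H]2O[C@@]2(C)CC=C)c1
F4 | step 3 | 4,4,5,5-tetramethyl-2-[(1Z)-2-methylpenta-1,4-dienyl]-1,3,2-dioxaborolane | C=CC/C(C)=C\B1OC(C)(C)C(C)(C)O1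
F5 | step 3 | [(1Z)-2-methylpenta-1,4-dienyl]boronic acid | C=CC/C(C)=C\B(O)O
F6 | step 8 | (2R,3R)-3-hydroxy-2-methyl-2-(prop-2-enyl)-3,4-dihydro-2H-chromene-6-carboxylic acid | OC(=O)c1ccc2c(c1)C[C@@H](O)[C@@](C)(CC=C)O2
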